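At late times the readings levelled off below full conversion: Thursday's at 81.9%, Sunday's at 93.0% and Tuesday's at 93.5%.

| flask | free monomer | protic impurity | initiator | remark | time |
|---|---|---|---|---|---|
| Thursday's | 0.050 M | 0.050 M | 4 mol% | run made earlier |  |
| Sunday's | 0.050 M | 0.050 M | 15 mol% | run made earlier |  |
| Tuesday's | 0.078 M | 0.050 M | 10 mol% | run made earlier |  |
| dusk | 0.080 M | 0.0500 M | 3 mol% |  | 25 min |
| winter | 0.050 M | 0.0500 M | 10 mol% |  | 25 min |

| run | time / min | monomer in chains / % |
|---|---|---|
| Thursday's | 0.833 | 30.0 |
| Thursday's | 2.50 | 66.8 |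
| Thursday's | 4.00 | 75.9 |
| Thursday's | 6.00 | 80.1 |
| Thursday's | 10.0 | 81.5 |
| Thursday's | 12.0 | 81.9 |
| Sunday's | 1.00 | 76.0 |
| Sunday's | 1.50 | 86.9 |
| Sunday's | 3.00 | 91.7 |
| Sunday's | 5.00 | 92.3 |
| Sunday's | 8.00 | 92.9 |
| Sunday's | 12.0 | 93.0 |
| Tuesday's | 1.00 | 81.1 |
| Tuesday's | 2.00 | 91.7 |
| Tuesday's | 4.00 | 93.0 |
| Tuesday's | 6.00 | 93.3 |
| Tuesday's | 12.0 | 93.5 |

(scatter of a reading: 0.5 percentage points)

- the earlier runs were read with a standard deviation of 0.5 percentage points
- where the amount of free monomer changes, what is given in equivalents or mol% on it follows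

* which of the two ends with the higher amount of monomer in chains, in percent of the free monomer charged ("neither" if they lie within 2 percentage points) (dusk / winter / neither)
* monomer in chains at the end, in percent of the free monomer charged, dusk
* monomer in chains at the end, in percent of the free monomer charged, winter

I assumed that protic impurity and growing chains competed for the free monomer. With [protic impurity] held at 0.0500 M, the monomer lost per monomer in chains should then fall as [initiator] rises. So I defined the loss product: the plateau ratio of lost monomer to monomer in chains, the inverse of a selectivity factor, times the charged [initiator]. Read from Sunday's plateau it was 5.65 × 10⁻⁴ M. Tuesday's, with more free monomer, read 5.42 × 10⁻⁴ M. Thursday's, with less [initiator], read 4.42 × 10⁻⁴ M.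

I used Thursday's value for dusk, charged at 0.00240 M, and Sunday's for winter, charged at 0.00500 M. Thursday's last two readings differed by 0.4 percentage points, so I took 25 min as the plateau. My reckoning gave 84.4% for dusk and 89.9% for winter. In my reckoning winter led by 5.5 points, beyond the margin of 2 points.

The forecast also chose winter, but with slightly different numbers: 84% for dusk and 90.4% for winter. Its ground was that “Sunday and Tuesday nearly coincide despite different monomer charges”.

Dusk ended at 85.1% and winter at 89.9%, so winter stood higher.

    protic impurity + free monomer → quenched substrate (k = 2.70 M⁻¹ min⁻¹)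
    free monomer + living end → monomer in chains + living end, rate k2*[living end]*[free monomer] (k = 320 M⁻¹ min⁻¹)
    2 initiator → spent initiator (k = 6.00 M⁻¹ min⁻¹)
    free monomer + initiator → living end + monomer in chains (k = 65.0 M⁻¹ min⁻¹)

Free monomer stood at 0% in winter, with quenched substrate at 10.1%. Read back from the results, the loss product was 4.21 × 10⁻⁴ M for dusk and 5.65 × 10⁻⁴ M for winter. The neighbouring flask was winter with 40 mol% initiator, charged at 0.0200 M. Sunday's loss product gave it 97.3%. That flask ended at 95.9%, and at 25.0 min its living end stood at 0.0123 M.

The data come from a simulation for an exercise; the scatter is artificial.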